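**Retrosynthetic overview**

1. Numbering and enabling feature: the ring atoms are C1 (CH–OAc), C2, C3(Me)=C4, C5, C6, C7 (C(Me)OH), C8=C9, C10 (CH–iPr), C11, C12, C13 (C(Me)CHO); the target is (1S,3E,7R,8E,10S,13S). In the 13-membered carbocycle the ring bond C9–C10 joins the sp2 carbon C9 of the E-alkene C8=C9 to the secondary sp3 stereocentre C10, which carries only H, isopropyl and a ring CH2. This is the retron of a stereoretentive 1,2-metallate (Zweifel) olefination.
2. Key disconnection: C9–C10 is cut into a (Z)-alkenyl iodide at C9 and a (10S)-pinacol boronic ester at C10 in one open chain.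
3. Ring order: iodine–lithium exchange first closes a 14-membered cyclic boronate (C9–B–C10); this contracts with extrusion of boron to the 13-membered ring, fixing the C9–C10 bond, the E-alkene and the C10 configuration. No other ring is made.
4. Open chain: C10–B and the isopropyl group come from a sparteine-mediated lithiation–borylation of a C10 carbamate; C1–C2 comes from an α-selective allylbarium addition, and C1 is set by CBS reduction.
5. Fragments: C2–C9 from geraniol (Sharpless epoxide → tertiary propargylic alcohol, sets C7); C1 and C10–C13 from geranyl acetate (Sharpless epoxide → stereospecific semipinacol shift, sets the quaternary C13).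

Key step: step 20

Remark: TBS = tert-butyldimethylsilyl, Cb = C(O)N(i-Pr)2, pin = pinacolato. Geraniol, geranyl acetate, i-PrBpin and (+)-sparteine are taken as commercial. The descriptor at C13 is R while the carbon bears CH2O and becomes S when CH2OH is oxidised to CHO (priority change only).

**Route**

Step 1
Reactants: 1 geraniol
Product: 2 (2R,3R)-2,3-epoxygeraniol
Conditions: Ti(OiPr)4 (5 mol %), D-(−)-diethyl tartrate (7 mol %), t-BuOOH, 4 Å sieves, CH2Cl2, −20 °C
Reagents that add atoms: tert-butyl hydroperoxide, CC(C)(C)OO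
Why: Sharpless asymmetric epoxidation of the allylic 2,3-alkene; the D-(−)-tartrate complex should deliver oxygen to the face that gives the (2R,3R)-epoxide (this becomes C7), and the remote 6,7-alkene is not touched.

Step 2
Reactants: 2 (2R,3R)-2,3-epoxygeraniol
Product: 3 (2S,3R)-2-(chloromethyl)-3-methyl-3-(4-methylpent-3-en-1-yl)oxirane
Conditions: PPh3, CCl4, NaHCO3, reflux
Reagents that add atoms: carbon tetrachloride, ClC(Cl)(Cl)Cl
Why: Appel reaction under neutral conditions converts the primary alcohol into the chloride without opening the trisubstituted epoxide.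

Step 3
Reactants: 3 epoxy chloride
Product: 6 (3R)-3,7-dimethyl-1-(trimethylsilyl)oct-6-en-1-yn-3-ol, via dilithium alkynolate 4 (not isolated), via bis-silyl alkynol 5 (not isolated)
Conditions: n-BuLi (3.5 equiv), THF, −78 → −30 °C; Me3SiCl (3 equiv), −78 °C → rt; then 1 M HCl, THF, 0 °C
Reagents that add atoms: chlorotrimethylsilane, C[Si](C)(C)Cl
Why: Base-induced double elimination of a 2,3-epoxy chloride (α-deprotonation, epoxide opening, loss of HCl) should give the tertiary propargylic alkoxide with the C–O bond of the stereocentre untouched (retention, C7 = R); the acetylide is then C-silylated and the labile O–SiMe3 group is hydrolysed on work-up.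

Step 4
Reactants: 6 silyl alkynol
Product: 7 tert-butyl{[(3R)-3,7-dimethyl-1-(trimethylsilyl)oct-6-en-1-yn-3-yl]oxy}dimethylsilane
Conditions: TBSOTf, 2,6-lutidine, CH2Cl2, 0 °C → rt
Reagents that add atoms: tert-butyldimethylsilyl triflate, CC(C)(C)[Si](C)(C)OS(=O)(=O)C(F)(F)F
Why: Silyl triflate silylation of a tertiary alcohol; the bulky TBS group is chosen because it must later resist O-to-C migration in step 20.

Step 5
Reactants: 7 TBS ether
Product: 8 (2E,6R)-6-(tert-butyldimethylsilyloxy)-2,6-dimethyl-8-(trimethylsilyl)oct-2-en-7-yn-1-ol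
Conditions: SeO2 (0.5 equiv), t-BuOOH (2 equiv), salicylic acid (10 mol %), CH2Cl2, rt
Reagents that add atoms: selenium dioxide, O=[Se]=O (oxygen carrier, replenished by tert-butyl hydroperoxide, CC(C)(C)OO)
Why: Selenium dioxide allylic oxidation (ene reaction then [2,3]-sigmatropic shift) is selective for the E-methyl group of an isopropylidene terminus and should give the E-allylic alcohol whose carbinol carbon becomes C2.

Step 6
Reactants: 8 allylic alcohol
Product: 9 tert-butyl{[(3R,6E)-8-chloro-3,7-dimethyl-1-(trimethylsilyl)oct-6-en-1-yn-3-yl]oxy}dimethylsilane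
Conditions: PPh3, CCl4, CH2Cl2, rt
Reagents that add atoms: carbon tetrachloride, ClC(Cl)(Cl)Cl
Why: Appel reaction of a primary allylic alcohol proceeds by direct displacement without allylic transposition or loss of the E geometry.

Step 7
Reactants: 10 geranyl acetate
Product: 12 (2E)-6-hydroxy-3-methylhex-2-en-1-yl acetate, via aldehyde 11 (not isolated)
Conditions: O3 (1 equiv), pyridine, CH2Cl2/MeOH, −78 °C; then NaBH4, −78 → 0 °C
Reagents that add atoms: ozone, [O-][O+]=O
Why: Ozonolysis with one equivalent of ozone cleaves the electron-rich 6,7-alkene in preference to the 2,3-alkene deactivated by the allylic acetate, and borohydride work-up reduces the aldehyde.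

Step 8
Reactants: 12 hydroxy acetate
Product: 13 (2E)-6-(N,N-diisopropylcarbamoyloxy)-3-methylhex-2-en-1-yl acetate
Conditions: i-Pr2NC(O)Cl, Et3N, DMAP (10 mol %), CH2Cl2, reflux
Reagents that add atoms: N,N-diisopropylcarbamoyl chloride, CC(C)N(C(C)C)C(Cl)=O
Why: Carbamoylation of the primary alcohol installs the directing and leaving group for the later lithiation–borylation at C10.

Step 9
Reactants: 13 carbamate acetate
Product: 14 (4E)-6-hydroxy-4-methylhex-4-en-1-yl N,N-diisopropylcarbamate
Conditions: K2CO3, MeOH, rt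
Reagents that add atoms: none
Why: Methanolysis removes the acetate while the hindered carbamate is inert.

Step 10
Reactants: 14 allylic alcohol
Product: 15 3-[(2R,3R)-3-(hydroxymethyl)-2-methyloxiran-2-yl]propyl N,N-diisopropylcarbamate
Conditions: Ti(OiPr)4 (5 mol %), D-(−)-diethyl tartrate (7 mol %), t-BuOOH, 4 Å sieves, CH2Cl2, −20 °C
Reagents that add atoms: tert-butyl hydroperoxide, CC(C)(C)OO
Why: Sharpless asymmetric epoxidation; the D-(−)-tartrate complex should give the (2R,3R)-epoxide, which carries the stereochemical information for C13.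

Step 11
Reactants: 15 epoxy alcohol
Product: 16 3-[(2R,3R)-3-(tert-butyldimethylsilyloxymethyl)-2-methyloxiran-2-yl]propyl N,N-diisopropylcarbamate
Conditions: TBSCl, imidazole, DMF, 0 °C → rt
Reagents that add atoms: tert-butyldimethylsilyl chloride, CC(C)(C)[Si](C)(C)Cl
Why: Silylation of the primary alcohol gives the epoxy silyl ether needed for the rearrangement.

Step 12
Reactants: 16 epoxy silyl ether
Product: 17 (4R)-5-(tert-butyldimethylsilyloxy)-4-formyl-4-methylpentyl N,N-diisopropylcarbamate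
Conditions: MeAl(OC6H2-4-Br-2,6-t-Bu2)2 (2.5 equiv, from AlMe3 and the phenol), CH2Cl2, −78 → −20 °C
Reagents that add atoms: none
Why: Organoaluminium-promoted semipinacol rearrangement of a 2,3-epoxy silyl ether: the bulky Lewis acid opens the epoxide at the tertiary carbon and the siloxymethyl group migrates anti to the departing C–O bond, so the epoxide configuration is transferred to the quaternary carbon (C13), the former epoxide CH becomes the aldehyde (future C1) and the CH2OTBS arm is the future formyl carbon.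

Step 13
Reactants: 9 allylic chloride; 17 aldehyde
Product: 19 C1-epimeric 9,10-seco alcohol (C1 OH; C7 OTBS; C13 CH2OTBS; C8≡C9–SiMe3; C10H2–OCb), via allylbarium chloride 18 (not isolated)
Conditions: BaI2, lithium biphenylide (LiC12H10, 2 equiv), THF, rt; 9, −78 °C; then 17, −78 °C
Reagents that add atoms: none
Why: Allylbarium reagents add to aldehydes through the α-carbon with retention of alkene geometry, which should give the linear homoallylic alcohol (C1–C2 bond) with E-C3=C4 intact; C1 forms without control and is corrected in steps 14 and 15.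

Step 14
Reactants: 19 seco alcohol
Product: 20 9,10-seco C1 ketone
Conditions: Dess–Martin periodinane, NaHCO3, CH2Cl2, 0 °C → rt
Reagents that add atoms: none
Why: Dess–Martin oxidation under buffered conditions should give the β,γ-unsaturated ketone without moving the C3=C4 alkene into conjugation.

Step 15
Reactants: 20 ketone
Product: 21 (1S)-9,10-seco alcohol
Conditions: (R)-2-methyl-CBS-oxazaborolidine (0.5 equiv), catecholborane, toluene, −78 → −40 °C
Reagents that add atoms: none
Why: Corey–Bakshi–Shibata reduction: the (R)-oxazaborolidine distinguishes the quaternary C13 (large) from the C2 methylene (small) and should deliver hydride to give the (1S)-alcohol by reagent control.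

Step 16
Reactants: 21 (1S)-alcohol
Product: 22 (1S)-9,10-seco tris(TBS) ether carbamate
Conditions: TBSOTf, 2,6-lutidine, CH2Cl2, −78 → 0 °C
Reagents that add atoms: tert-butyldimethylsilyl triflate, CC(C)(C)[Si](C)(C)OS(=O)(=O)C(F)(F)F
Why: Silyl triflate silylation protects the hindered secondary alcohol against the organolithium reagents of steps 17 and 20.

Step 17
Reactants: 22 carbamate
Product: 25 (10S)-C10 pinacol boronic ester (C8≡C9–SiMe3), via lithiated carbamate 23 (not isolated), via boronate complex 24 (not isolated)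
Conditions: s-BuLi, (+)-sparteine, Et2O, −78 °C, 5 h; i-PrBpin, −78 °C; MgBr2·OEt2, −78 °C → reflux
Reagents that add atoms: 2-isopropyl-4,4,5,5-tetramethyl-1,3,2-dioxaborolane, CC(C)B1OC(C)(C)C(C)(C)O1
Why: Sparteine-mediated lithiation–borylation: s-BuLi/(+)-sparteine removes the pro-R proton of the primary carbamate, the (R)-lithiated carbamate adds to boron with retention, and 1,2-migration of isopropyl with inversion expels the carbamate to give the (10S)-secondary boronic ester by reagent control.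

Step 18
Reactants: 25 boronic ester
Product: 26 (10S)-boronic ester 1-iodoalkyne
Conditions: N-iodosuccinimide, AgNO3 (10 mol %), acetone, rt, dark
Reagents that add atoms: N-iodosuccinimide, O=C1CCC(=O)N1I
Why: Silver-catalysed iododesilylation of an alkynylsilane should give the 1-iodoalkyne without touching the alkyl boronic ester, the silyl ethers or the trisubstituted alkene.

Step 19
Reactants: 26 iodoalkyne
Product: 27 (8Z,10S)-alkenyl iodide boronic ester
Conditions: 2-nitrobenzenesulfonyl hydrazide, Et3N, THF/i-PrOH, rt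
Reagents that add atoms: none
Why: Diimide reduction adds two hydrogens syn to the iodoalkyne and should give the (Z)-alkenyl iodide; the trisubstituted alkene, the C–I bond and the boronic ester are inert to diimide.

Step 20
Reactants: 27 (Z)-alkenyl iodide boronic ester
Product: 31 macrocyclic tris(TBS) ether (1S,3E,7R,8E,10S,13R), via alkenyllithium 28 (not isolated), via cyclic boronate complex 29 (not isolated), via iodo boronic ester 30 (not isolated)
Conditions: t-BuLi (2.05 equiv) added to 27 (1 mM in Et2O), −100 → −78 °C; I2, THF/MeOH, −78 °C; NaOMe, MeOH, −78 °C → rt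
Reagents that add atoms: none
Why: Proposed new method: iodine–lithium exchange converts 27 into the (Z)-alkenyllithium 28, whose C9 adds to the boron on C10 to give the 14-membered cyclic boronate complex 29; iodine then forms an iodonium ion on C8=C9, C10 migrates from boron to C9 anti to the new C8–I bond (1,2-metallate shift, the C9–C10 bond) to give the β-iodo boronic ester 30, and methoxide-induced anti elimination of boron and iodine gives the alkene. The closest known reaction type is the intermolecular Zweifel olefination of enantioenriched secondary pinacol boronic esters with alkenyllithiums, and capture of freshly exchanged organolithiums by boron esters (in situ quench, small cyclic boronate complexes) is established; only the macrocyclic setting is new. Ring closure: the boracycle closes by addition of C9–Li to boron, and the 13-membered carbocycle arises from it by ring contraction with extrusion of boron, so no separate C–C macrocyclisation is needed. No new stereocentre is created: C10 keeps its configuration because the migrating carbon moves with retention, and the E geometry of C8=C9 follows from anti addition then anti elimination on the Z-alkenyl boronate (net inversion of alkene geometry). The step needs exchange to outrun attack of t-BuLi on boron (the α-branched Bpin is hindered, and t-BuLi is added to cold dilute 27), cyclisation to outrun oligomerisation (high dilution), and no 1,4 O-to-C silyl shift in 28 (bulky tertiary OTBS, Et2O, −78 °C).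

Step 21
Reactants: 31 macrocyclic tris(TBS) ether
Product: 32 macrocyclic triol (1S,3E,7R,8E,10S,13R)
Conditions: Bu4NF (10 equiv), THF, 50 °C
Reagents that add atoms: none
Why: Fluoride should cleave all three silyl ethers, and the triol has no base-sensitive group.

Step 22
Reactants: 32 triol
Product: 33 β-hydroxy aldehyde (1S,3E,7R,8E,10S,13S)
Conditions: TEMPO (20 mol %), PhI(OAc)2 (1.2 equiv), CH2Cl2, rt
Reagents that add atoms: none
Why: Oxoammonium (TEMPO) oxidation is selective for the primary alcohol over the secondary and tertiary ones and stops at the aldehyde; the α-carbon is quaternary, so neither epimerisation nor elimination is possible.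

Step 23
Reactants: 33 β-hydroxy aldehyde
Product: 34 target CNP0106239.1
Conditions: Ac2O, pyridine, DMAP (5 mol %), CH2Cl2, 0 °C
Reagents that add atoms: acetic anhydride, CC(=O)OC(C)=O
Why: Acylation of the secondary C1 alcohol; the tertiary allylic C7 alcohol should be too hindered to react under these mild conditions.

**Compound list**

1 | geraniol, (2E)-3,7-dimethylocta-2,6-dien-1-ol | CC(C)=CCC/C(C)=C/CO | starting material
2 | (2R,3R)-2,3-epoxygeraniol | OC[C@H]1O[C@]1(C)CCC=C(C)C | intermediate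
3 | (2S,3R)-2-(chloromethyl)-3-methyl-3-(4-methylpent-3-en-1-yl)oxirane | ClC[C@H]1O[C@]1(C)CCC=C(C)C | intermediate
4 | dilithium salt (alkoxide and acetylide) of (3R)-3,7-dimethyloct-6-en-1-yn-3-ol | CC(C)=CCC[C@@](C)(O[Li])C#C[Li] | intermediate (not isolated)
5 | (3R)-3,7-dimethyl-1-(trimethylsilyl)-3-(trimethylsilyloxy)oct-6-en-1-yne | CC(C)=CCC[C@@](C)(O[Si](C)(C)C)C#C[Si](C)(C)C | intermediate (not isolated)
6 | (3R)-3,7-dimethyl-1-(trimethylsilyl)oct-6-en-1-yn-3-ol | CC(C)=CCC[C@@](C)(O)C#C[Si](C)(C)C | intermediate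
7 | tert-butyl{[(3R)-3,7-dimethyl-1-(trimethylsilyl)oct-6-en-1-yn-3-yl]oxy}dimethylsilane | CC(C)=CCC[C@@](C)(O[Si](C)(C)C(C)(C)C)C#C[Si](C)(C)C | intermediate
8 | (2E,6R)-6-(tert-butyldimethylsilyloxy)-2,6-dimethyl-8-(trimethylsilyl)oct-2-en-7-yn-1-ol | OC/C(C)=C/CC[C@@](C)(O[Si](C)(C)C(C)(C)C)C#C[Si](C)(C)C | intermediate
9 | tert-butyl{[(3R,6E)-8-chloro-3,7-dimethyl-1-(trimethylsilyl)oct-6-en-1-yn-3-yl]oxy}dimethylsilane | ClC/C(C)=C/CC[C@@](C)(O[Si](C)(C)C(C)(C)C)C#C[Si](C)(C)C | intermediate
10 | geranyl acetate | CC(C)=CCC/C(C)=C/COC(C)=O | starting material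
11 | (2E)-3-methyl-6-oxohex-2-en-1-yl acetate | O=CCC/C(C)=C/COC(C)=O | intermediate (not isolated)
12 | (2E)-6-hydroxy-3-methylhex-2-en-1-yl acetate | OCCC/C(C)=C/COC(C)=O | intermediate
13 | (2E)-6-(N,N-diisopropylcarbamoyloxy)-3-methylhex-2-en-1-yl acetate | CC(C)N(C(C)C)C(=O)OCCC/C(C)=C/COC(C)=O | intermediate
14 | (4E)-6-hydroxy-4-methylhex-4-en-1-yl N,N-diisopropylcarbamate | CC(C)N(C(C)C)C(=O)OCCC/C(C)=C/CO | intermediate
15 | 3-[(2R,3R)-3-(hydroxymethyl)-2-methyloxiran-2-yl]propyl N,N-diisopropylcarbamate | OC[C@H]1O[C@]1(C)CCCOC(=O)N(C(C)C)C(C)C | intermediate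
16 | 3-[(2R,3R)-3-(tert-butyldimethylsilyloxymethyl)-2-methyloxiran-2-yl]propyl N,N-diisopropylcarbamate | CC(C)(C)[Si](C)(C)OC[C@H]1O[C@]1(C)CCCOC(=O)N(C(C)C)C(C)C | intermediate
17 | (4R)-5-(tert-butyldimethylsilyloxy)-4-formyl-4-methylpentyl N,N-diisopropylcarbamate | CC(C)N(C(C)C)C(=O)OCCC[C@](C=O)(C)CO[Si](C)(C)C(C)(C)C | intermediate
18 | allylbarium chloride derived from 9 (barium on C2) | Cl[Ba]C/C(C)=C/CC[C@@](C)(O[Si](C)(C)C(C)(C)C)C#C[Si](C)(C)C | intermediate (not isolated)
19 | C1-epimeric 9,10-seco alcohol (C1 OH; C7 OTBS; C13 CH2OTBS; C8≡C9–SiMe3; C10H2–OCb; 7R,13R) | OC(C/C(C)=C/CC[C@@](C)(O[Si](C)(C)C(C)(C)C)C#C[Si](C)(C)C)[C@@](C)(CO[Si](C)(C)C(C)(C)C)CCCOC(=O)N(C(C)C)C(C)C | intermediate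
20 | 9,10-seco C1 ketone (7R,13R) | O=C(C/C(C)=C/CC[C@@](C)(O[Si](C)(C)C(C)(C)C)C#C[Si](C)(C)C)[C@@](C)(CO[Si](C)(C)C(C)(C)C)CCCOC(=O)N(C(C)C)C(C)C | intermediate
21 | (1S,7R,13R)-9,10-seco alcohol | O[C@@H](C/C(C)=C/CC[C@@](C)(O[Si](C)(C)C(C)(C)C)C#C[Si](C)(C)C)[C@@](C)(CO[Si](C)(C)C(C)(C)C)CCCOC(=O)N(C(C)C)C(C)C | intermediate
22 | (1S,7R,13R)-9,10-seco tris(TBS) ether carbamate | CC(C)(C)[Si](C)(C)O[C@@H](C/C(C)=C/CC[C@@](C)(O[Si](C)(C)C(C)(C)C)C#C[Si](C)(C)C)[C@@](C)(CO[Si](C)(C)C(C)(C)C)CCCOC(=O)N(C(C)C)C(C)C | intermediate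
23 | (10R)-C10-lithiated carbamate (sparteine complex) | CC(C)(C)[Si](C)(C)O[C@@H](C/C(C)=C/CC[C@@](C)(O[Si](C)(C)C(C)(C)C)C#C[Si](C)(C)C)[C@@](C)(CO[Si](C)(C)C(C)(C)C)CC[C@@H]([Li])OC(=O)N(C(C)C)C(C)C | intermediate (not isolated)
24 | lithium isopropyl(pinacolato)boronate complex at C10 | CC(C)(C)[Si](C)(C)O[C@@H](C/C(C)=C/CC[C@@](C)(O[Si](C)(C)C(C)(C)C)C#C[Si](C)(C)C)[C@@](C)(CO[Si](C)(C)C(C)(C)C)CC[C@H](OC(=O)N(C(C)C)C(C)C)[B-]1(C(C)C)OC(C)(C)C(C)(C)O1.[Li+] | intermediate (not isolated)
25 | (1S,7R,10S,13R)-C10 pinacol boronic ester with C8≡C9–SiMe3 | CC(C)(C)[Si](C)(C)O[C@@H](C/C(C)=C/CC[C@@](C)(O[Si](C)(C)C(C)(C)C)C#C[Si](C)(C)C)[C@@](C)(CO[Si](C)(C)C(C)(C)C)CC[C@@H](C(C)C)B1OC(C)(C)C(C)(C)O1 | intermediate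
26 | (1S,7R,10S,13R)-boronic ester 1-iodoalkyne | CC(C)(C)[Si](C)(C)O[C@@H](C/C(C)=C/CC[C@@](C)(O[Si](C)(C)C(C)(C)C)C#CI)[C@@](C)(CO[Si](C)(C)C(C)(C)C)CC[C@@H](C(C)C)B1OC(C)(C)C(C)(C)O1 | intermediate
27 | (1S,7R,8Z,10S,13R)-alkenyl iodide boronic ester | CC(C)(C)[Si](C)(C)O[C@@H](C/C(C)=C/CC[C@@](C)(O[Si](C)(C)C(C)(C)C)/C=C\I)[C@@](C)(CO[Si](C)(C)C(C)(C)C)CC[C@@H](C(C)C)B1OC(C)(C)C(C)(C)O1 | intermediate
28 | (Z)-C9 alkenyllithium | CC(C)(C)[Si](C)(C)O[C@@H](C/C(C)=C/CC[C@@](C)(O[Si](C)(C)C(C)(C)C)/C=C\[Li])[C@@](C)(CO[Si](C)(C)C(C)(C)C)CC[C@@H](C(C)C)B1OC(C)(C)C(C)(C)O1 | intermediate (not isolated)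
29 | 14-membered cyclic lithium boronate complex (C9–B–C10 in the ring; Z-alkenyl) | CC(C)(C)[Si](C)(C)O[C@H]1C/C(C)=C/CC[C@@](C)(O[Si](C)(C)C(C)(C)C)/C=C\[B-]2(OC(C)(C)C(C)(C)O2)[C@H](C(C)C)CC[C@]1(C)CO[Si](C)(C)C(C)(C)C.[Li+] | intermediate (not isolated)
30 | 13-membered β-iodo boronic ester (C8–I and C9–Bpin; anti adduct, one of the two convergent facial isomers drawn) | CC(C)(C)[Si](C)(C)O[C@H]1C/C(C)=C/CC[C@@](C)(O[Si](C)(C)C(C)(C)C)[C@@H](I)[C@@H](B2OC(C)(C)C(C)(C)O2)[C@H](C(C)C)CC[C@]1(C)CO[Si](C)(C)C(C)(C)C | intermediate (not isolated)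
31 | macrocyclic tris(TBS) ether (1S,3E,7R,8E,10S,13R) | CC(C)(C)[Si](C)(C)O[C@H]1C/C(C)=C/CC[C@@](C)(O[Si](C)(C)C(C)(C)C)/C=C/[C@H](C(C)C)CC[C@]1(C)CO[Si](C)(C)C(C)(C)C | intermediate
32 | macrocyclic triol (1S,3E,7R,8E,10S,13R) | O[C@H]1C/C(C)=C/CC[C@@](C)(O)/C=C/[C@H](C(C)C)CC[C@]1(C)CO | intermediate
33 | β-hydroxy aldehyde (1S,3E,7R,8E,10S,13S) | O[C@H]1C/C(C)=C/CC[C@@](C)(O)/C=C/[C@H](C(C)C)CC[C@]1(C)C=O | intermediate
34 | CNP0106239.1, (1S,3E,7R,8E,10S,13S)-13-formyl-7-hydroxy-10-isopropyl-3,7,13-trimethylcyclotrideca-3,8-dien-1-yl acetate | CC(=O)O[C@H]1C/C(C)=C/CC[C@@](C)(O)/C=C/[C@H](C(C)C)CC[C@]1(C)C=O | target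

**Step count and risks**

Total step count: 23. Longest linear sequence: 17 steps (steps 1–6 then 13–23; the geranyl acetate branch, steps 7–12 then 13–23, is equally long).

Steps most likely to fail:

1. Step 20 (Proposed new method). What may go wrong: addition of t-BuLi to boron before the iodine–lithium exchange, intermolecular boronate formation leading to oligomers, or 1,4 oxygen-to-carbon silyl migration in the alkenyllithium. The fallback sets out from 25 and forms C9–C10 by the known intermolecular boron-to-carbon alkynylation, then closes the ring by alkyne metathesis. Boronic ester 25 is treated with 1-lithiovinyl N,N-diisopropylcarbamate and then I2/NaOMe to give the C10 (1-carbamoyloxyvinyl) compound F1. LiN(i-Pr)2 eliminates the carbamate to give the C10 ethynyl compound F2, with retention at C10. K2CO3/MeOH removes the alkynyl silane to give the terminal diyne F3, and n-BuLi/MeI caps both alkynes to give the bis(prop-1-ynyl) compound F4. Ring-closing alkyne metathesis with Mo(≡CC6H4OMe-4)(OSiPh3)3 (toluene, 5 Å sieves, 80 °C) should close the 13-membered cycloalkyne tris(TBS) ether F5. Bu4NF gives the cycloalkyne triol F6, and trans-hydroalumination of the tertiary propargylic alcohol with NaAlH2(OCH2CH2OMe)2 in THF should give the E-allylic alcohol. The fallback comes back to the route at triol 32.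

2. Step 13. What may go wrong: attack through the γ-carbon or loss of alkene geometry in the allyl metal, and electron-transfer side reactions of activated barium with the functionalised chloride. The fallback sets out from 9 and 17 and uses sulfone chemistry. Chloride 9 and PhSO2Na in DMF give the allylic phenyl sulfone F7. Its lithio derivative (n-BuLi, THF, −78 °C) adds to aldehyde 17 through the sulfonyl-bearing carbon to give the β-hydroxy sulfone F8. Dess–Martin oxidation gives the β-keto sulfone F9, and SmI2 (divalent samarium) in THF/MeOH at −78 °C removes the sulfonyl group. The fallback comes back to the route at ketone 20.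

3. Step 17. What may go wrong: competing metalation or attack by s-BuLi elsewhere in the polyfunctional chain during the long deprotonation, and sluggish 1,2-migration of the branched isopropyl group. The fallback sets out from 16 and installs the chiral carbenoid precursor on this simple fragment. s-BuLi/(+)-sparteine (Et2O, −78 °C) then Bu3SnCl gives the α-stannyl carbamate epoxide F10. This is carried through the operations of steps 12 to 16: semipinacol shift to the stannyl aldehyde F11, allylbarium addition of 9 to the stannyl seco alcohol F12, Dess–Martin oxidation to the stannyl ketone F13, CBS reduction to the stannyl (1S)-alcohol F14, and silylation to the stannyl tris(TBS) ether F15. Tin–lithium exchange of F15 with n-BuLi (Et2O, −78 °C, retention) regenerates lithiated carbamate 23 without a late deprotonation; i-PrBpin and then MgBr2·OEt2 follow as in step 17. The fallback comes back to the route at boronic ester 25.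

Further compounds
F1 | step 20 | C10 (1-carbamoyloxyvinyl) compound | CC(C)(C)[Si](C)(C)O[C@@H](C/C(C)=C/CC[C@@](C)(O[Si](C)(C)C(C)(C)C)C#C[Si](C)(C)C)[C@@](C)(CO[Si](C)(C)C(C)(C)C)CC[C@@H](C(C)C)C(=C)OC(=O)N(C(C)C)C(C)C
F2 | step 20 | C10 ethynyl compound | CC(C)(C)[Si](C)(C)O[C@@H](C/C(C)=C/CC[C@@](C)(O[Si](C)(C)C(C)(C)C)C#C[Si](C)(C)C)[C@@](C)(CO[Si](C)(C)C(C)(C)C)CC[C@@H](C(C)C)C#C
F3 | step 20 | terminal diyne | CC(C)(C)[Si](C)(C)O[C@@H](C/C(C)=C/CC[C@@](C)(O[Si](C)(C)C(C)(C)C)C#C)[C@@](C)(CO[Si](C)(C)C(C)(C)C)CC[C@@H](C(C)C)C#C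
F4 | step 20 | bis(prop-1-ynyl) compound | CC(C)(C)[Si](C)(C)O[C@@H](C/C(C)=C/CC[C@@](C)(O[Si](C)(C)C(C)(C)C)C#CC)[C@@](C)(CO[Si](C)(C)C(C)(C)C)CC[C@@H](C(C)C)C#CC
F5 | step 20 | 13-membered cycloalkyne tris(TBS) ether | CC(C)(C)[Si](C)(C)O[C@H]1C/C(C)=C/CC[C@@](C)(O[Si](C)(C)C(C)(C)C)C#C[C@H](C(C)C)CC[C@]1(C)CO[Si](C)(C)C(C)(C)C
F6 | step 20 | cycloalkyne triol | O[C@H]1C/C(C)=C/CC[C@@](C)(O)C#C[C@H](C(C)C)CC[C@]1(C)CO
F7 | step 13 | allylic phenyl sulfone | O=S(=O)(C/C(C)=C/CC[C@@](C)(O[Si](C)(C)C(C)(C)C)C#C[Si](C)(C)C)c1ccccc1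
F8 | step 13 | β-hydroxy sulfone (diastereomer mixture) | OC(C(/C(C)=C/CC[C@@](C)(O[Si](C)(C)C(C)(C)C)C#C[Si](C)(C)C)S(=O)(=O)c1ccccc1)[C@@](C)(CO[Si](C)(C)C(C)(C)C)CCCOC(=O)N(C(C)C)C(C)C
F9 | step 13 | β-keto sulfone | O=C(C(/C(C)=C/CC[C@@](C)(O[Si](C)(C)C(C)(C)C)C#C[Si](C)(C)C)S(=O)(=O)c1ccccc1)[C@@](C)(CO[Si](C)(C)C(C)(C)C)CCCOC(=O)N(C(C)C)C(C)C
F10 | step 17 | α-stannyl carbamate epoxide | CC(C)(C)[Si](C)(C)OC[C@H]1O[C@]1(C)CC[C@H](OC(=O)N(C(C)C)C(C)C)[Sn](CCCC)(CCCC)CCCC
F11 | step 17 | stannyl aldehyde | O=C[C@@](C)(CO[Si](C)(C)C(C)(C)C)CC[C@H](OC(=O)N(C(C)C)C(C)C)[Sn](CCCC)(CCCC)CCCC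
F12 | step 17 | stannyl seco alcohol (C1 epimers) | OC(C/C(C)=C/CC[C@@](C)(O[Si](C)(C)C(C)(C)C)C#C[Si](C)(C)C)[C@@](C)(CO[Si](C)(C)C(C)(C)C)CC[C@H](OC(=O)N(C(C)C)C(C)C)[Sn](CCCC)(CCCC)CCCC
F13 | step 17 | stannyl ketone | O=C(C/C(C)=C/CC[C@@](C)(O[Si](C)(C)C(C)(C)C)C#C[Si](C)(C)C)[C@@](C)(CO[Si](C)(C)C(C)(C)C)CC[C@H](OC(=O)N(C(C)C)C(C)C)[Sn](CCCC)(CCCC)CCCC
F14 | step 17 | stannyl (1S)-alcohol | O[C@@H](C/C(C)=C/CC[C@@](C)(O[Si](C)(C)C(C)(C)C)C#C[Si](C)(C)C)[C@@](C)(CO[Si](C)(C)C(C)(C)C)CC[C@H](OC(=O)N(C(C)C)C(C)C)[Sn](CCCC)(CCCC)CCCC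
F15 | step 17 | stannyl tris(TBS) ether | CC(C)(C)[Si](C)(C)O[C@@H](C/C(C)=C/CC[C@@](C)(O[Si](C)(C)C(C)(C)C)C#C[Si](C)(C)C)[C@@](C)(CO[Si](C)(C)C(C)(C)C)CC[C@H](OC(=O)N(C(C)C)C(C)C)[Sn](CCCC)(CCCC)CCCC
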